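**Retrosynthetic overview**
- The target lactone comes from a hydrogenolytic ring switch: the benzylic ring C–O bond of a 5-(3,4-dimethoxyphenyl) lactone is cleaved and the freed acid closes onto the neighbouring CH2OH.
- The tertiary C–OH comes from enolate oxygenation of that 5-aryl lactone, anti to its adjacent carboxyl group (key C–O bond; sets the quaternary centre).
- The hydroxybenzyl arm comes from dianion alkylation of a trans aryl-paraconic acid with O-benzyl syringyl bromide (made from syringaldehyde).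
- The paraconic acid comes from a catalytic enantioselective hydrolactonization (C–O bond, new) of the Stobbe diacid from veratraldehyde and dimethyl succinate.
- Ring order: the sacrificial 5-aryl lactone is formed first, the target lactone last; both arenes are bought.

Assumption: the antipode of the chiral acid catalyst in step 4 that gives the (2S,3S) acid is fixed by an initial screen of both catalyst enantiomers.

**Step 1**
Reactants: 1 syringaldehyde (4-hydroxy-3,5-dimethoxybenzaldehyde); 2 benzyl bromide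
Product: 4 [4-(benzyloxy)-3,5-dimethoxyphenyl]methanol, via O-benzylsyringaldehyde 3 (not isolated)
Conditions: K2CO3, DMF, 60 °C; then NaBH4, MeOH, 0 °C
Reagents that add atoms: none
Why: Williamson etherification of the phenoxide followed by borohydride reduction of the aldehyde in the same flask; no stereocentre is involved.

**Step 2**
Reactants: 4 [4-(benzyloxy)-3,5-dimethoxyphenyl]methanol
Product: 5 2-(benzyloxy)-5-(bromomethyl)-1,3-dimethoxybenzene
Conditions: PBr3, CH2Cl2, 0 °C
Reagents that add atoms: phosphorus tribromide, BrP(Br)Br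
Why: Alcohol-to-bromide substitution through the phosphite ester (SN2 at an activated benzylic carbon); no stereocentre is involved.

**Step 3**
Reactants: 6 veratraldehyde (3,4-dimethoxybenzaldehyde); 7 dimethyl succinate
Product: 9 (E)-2-(3,4-dimethoxybenzylidene)succinic acid, via Stobbe half-ester 8 (not isolated)
Conditions: NaOMe, MeOH, reflux; then aq NaOH, reflux; HCl
Reagents that add atoms: sodium hydroxide, [Na+].[OH-]
Why: Stobbe condensation (aldol, paraconate lactone, E1cB ring opening) gives the E half-ester, which is saponified in the same pot; the E geometry is set in the E1cB step.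

**Step 4**
Reactants: 9 (E)-2-(3,4-dimethoxybenzylidene)succinic acid
Product: 10 (2S,3S)-2-(3,4-dimethoxyphenyl)-5-oxooxolane-3-carboxylic acid (trans)
Conditions: chiral IDPi Brønsted acid (5 mol %), CHCl3, 40 °C
Reagents that add atoms: none
Why: Proposed new method: a confined chiral imidodiphosphorimidate acid protonates the alkene carbon that bears CO2H while the CH2CO2H oxygen closes onto the developing 3,4-dimethoxybenzyl cation inside the chiral ion pair (concerted-asynchronous anti addition across the E alkene), so the benzylic C–O bond and the C3–H bond form together under kinetic control to give the trans (2S,3S) lactone, in which C3 is the centre that survives and C2 is sacrificial; the closest known reaction types are IDPi-catalysed asymmetric hydrolactonization of unactivated alkenoic acids and the racemic hot-acid lactonization of Stobbe acids to paraconic acids.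

**Step 5**
Reactants: 10 (2S,3S)-2-(3,4-dimethoxyphenyl)-5-oxooxolane-3-carboxylic acid; 5 2-(benzyloxy)-5-(bromomethyl)-1,3-dimethoxybenzene
Product: 11 (2S,3S,4S)-4-{[4-(benzyloxy)-3,5-dimethoxyphenyl]methyl}-2-(3,4-dimethoxyphenyl)-5-oxooxolane-3-carboxylic acid
Conditions: LiHMDS (2.2 equiv), THF, −78 °C; then 5, −78 to −30 °C; aq HCl
Reagents that add atoms: none
Why: Alkylation of the carboxylate/lactone-enolate dianion (paraconic acid dianion alkylation); the bromide enters C4 anti to the adjacent C3 carboxylate, and since C4 is planarized again in step 6 only the constitution matters here.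

**Step 6**
Reactants: 11 (2S,3S,4S)-4-{[4-(benzyloxy)-3,5-dimethoxyphenyl]methyl}-2-(3,4-dimethoxyphenyl)-5-oxooxolane-3-carboxylic acid
Product: 12 (2S,3R,4S)-4-{[4-(benzyloxy)-3,5-dimethoxyphenyl]methyl}-2-(3,4-dimethoxyphenyl)-4-hydroxy-5-oxooxolane-3-carboxylic acid
Conditions: KHMDS (2.3 equiv), THF, −78 °C; then 2-(phenylsulfonyl)-3-phenyloxaziridine; aq HCl
Reagents that add atoms: 2-(phenylsulfonyl)-3-phenyloxaziridine, O=S(=O)(c1ccccc1)N1OC1c1ccccc1
Why: Davis oxidation of the tetrasubstituted potassium enolate; oxygen is delivered to C4 on the face anti to the adjacent C3 carboxylate, which sets the tertiary alcohol (4S) with OH trans to the C3 carboxyl, the arrangement that becomes "OH cis to the dimethoxybenzyl group" after the ring switch.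

**Step 7**
Reactants: 12 (2S,3R,4S)-4-{[4-(benzyloxy)-3,5-dimethoxyphenyl]methyl}-2-(3,4-dimethoxyphenyl)-4-hydroxy-5-oxooxolane-3-carboxylic acid
Product: 13 (3S,4R,5S)-3-{[4-(benzyloxy)-3,5-dimethoxyphenyl]methyl}-5-(3,4-dimethoxyphenyl)-3-hydroxy-4-(hydroxymethyl)oxolan-2-one
Conditions: BH3·SMe2, THF, 0 °C to rt; then MeOH, H2O
Reagents that add atoms: none
Why: Chemoselective borane reduction of the carboxylic acid (via the acyloxyborane) in the presence of the lactone; no stereocentre is touched.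

**Step 8**
Reactants: 13 (3S,4R,5S)-3-{[4-(benzyloxy)-3,5-dimethoxyphenyl]methyl}-5-(3,4-dimethoxyphenyl)-3-hydroxy-4-(hydroxymethyl)oxolan-2-one
Product: 16 (3S,4S)-4-[(3,4-dimethoxyphenyl)methyl]-3-hydroxy-3-[(4-hydroxy-3,5-dimethoxyphenyl)methyl]oxolan-2-one, via phenol lactone 14 (not isolated), via open hydroxy acid 15 (not isolated)
Conditions: H2 (4 bar), 10% Pd/C, AcOH–EtOAc, 50 °C
Reagents that add atoms: none
Why: Hydrogenolysis removes the aryl benzyl ether and cleaves the benzylic lactone C–O bond, and the released γ-hydroxy acid lactonizes onto the primary alcohol (hydrogenolytic lactone transposition); the sacrificial benzylic centre becomes the CH2 of the dimethoxybenzyl group while the two remaining stereocentres are untouched.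

**Compound list**
1 | syringaldehyde (4-hydroxy-3,5-dimethoxybenzaldehyde) | COc1cc(C=O)cc(OC)c1O | starting material
2 | benzyl bromide | BrCc1ccccc1 | starting material
3 | 4-(benzyloxy)-3,5-dimethoxybenzaldehyde (O-benzylsyringaldehyde) | COc1cc(C=O)cc(OC)c1OCc1ccccc1 | intermediate
4 | [4-(benzyloxy)-3,5-dimethoxyphenyl]methanol | COc1cc(CO)cc(OC)c1OCc1ccccc1 | intermediate
5 | 2-(benzyloxy)-5-(bromomethyl)-1,3-dimethoxybenzene | COc1cc(CBr)cc(OC)c1OCc1ccccc1 | intermediate
6 | veratraldehyde (3,4-dimethoxybenzaldehyde) | COc1ccc(C=O)cc1OC | starting material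
7 | dimethyl succinate | COC(=O)CCC(=O)OC | starting material
8 | (E)-4-(3,4-dimethoxyphenyl)-3-(methoxycarbonyl)but-3-enoic acid (Stobbe half-ester) | COC(=O)/C(CC(O)=O)=C/c1ccc(OC)c(OC)c1 | intermediate
9 | (E)-2-(3,4-dimethoxybenzylidene)succinic acid | OC(=O)/C(CC(O)=O)=C/c1ccc(OC)c(OC)c1 | intermediate
10 | (2S,3S)-2-(3,4-dimethoxyphenyl)-5-oxooxolane-3-carboxylic acid | OC(=O)[C@H]1CC(=O)O[C@@H]1c1ccc(OC)c(OC)c1 | intermediate
11 | (2S,3S,4S)-4-{[4-(benzyloxy)-3,5-dimethoxyphenyl]methyl}-2-(3,4-dimethoxyphenyl)-5-oxooxolane-3-carboxylic acid | OC(=O)[C@H]1[C@H](Cc2cc(OC)c(OCc3ccccc3)c(OC)c2)C(=O)O[C@@H]1c1ccc(OC)c(OC)c1 | intermediate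
12 | (2S,3R,4S)-4-{[4-(benzyloxy)-3,5-dimethoxyphenyl]methyl}-2-(3,4-dimethoxyphenyl)-4-hydroxy-5-oxooxolane-3-carboxylic acid | OC(=O)[C@H]1[C@@](O)(Cc2cc(OC)c(OCc3ccccc3)c(OC)c2)C(=O)O[C@@H]1c1ccc(OC)c(OC)c1 | intermediate
13 | (3S,4R,5S)-3-{[4-(benzyloxy)-3,5-dimethoxyphenyl]methyl}-5-(3,4-dimethoxyphenyl)-3-hydroxy-4-(hydroxymethyl)oxolan-2-one | OC[C@H]1[C@@](O)(Cc2cc(OC)c(OCc3ccccc3)c(OC)c2)C(=O)O[C@@H]1c1ccc(OC)c(OC)c1 | intermediate
14 | (3S,4R,5S)-5-(3,4-dimethoxyphenyl)-3-hydroxy-3-[(4-hydroxy-3,5-dimethoxyphenyl)methyl]-4-(hydroxymethyl)oxolan-2-one (phenol lactone) | OC[C@H]1[C@@](O)(Cc2cc(OC)c(O)c(OC)c2)C(=O)O[C@@H]1c1ccc(OC)c(OC)c1 | intermediate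
15 | (2S,3S)-4-(3,4-dimethoxyphenyl)-2-hydroxy-2-[(4-hydroxy-3,5-dimethoxyphenyl)methyl]-3-(hydroxymethyl)butanoic acid (open hydroxy acid) | COc1ccc(C[C@@H](CO)[C@@](O)(Cc2cc(OC)c(O)c(OC)c2)C(O)=O)cc1OC | intermediate
16 | (3S,4S)-4-[(3,4-dimethoxyphenyl)methyl]-3-hydroxy-3-[(4-hydroxy-3,5-dimethoxyphenyl)methyl]oxolan-2-one (CNP0553772.1) | COc1ccc(C[C@H]2COC(=O)[C@]2(O)Cc2cc(OC)c(O)c(OC)c2)cc1OC | target

**Step count**
Total steps: 8. Longest linear sequence: 6 steps (steps 3 to 8, from veratraldehyde); steps 1 and 2 make the bromide used in step 5.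

**Three steps most likely to fail**

Step 4 (the proposed new hydrolactonization). The ester-conjugated alkene may protonate slowly, the diacid may be poorly soluble, and the electron-rich benzylic lactone may re-ionize under the strong acid and lose enantiopurity. The fallback replaces the catalytic C–O closure by an auxiliary-controlled aldol and uses known chemistry only. It sets out from 6 and comes back at 10. (S)-4-Benzyloxazolidin-2-one is N-acylated with methyl 4-chloro-4-oxobutanoate (n-BuLi, THF, −78 °C) to give methyl 4-[(4S)-4-benzyl-2-oxo-1,3-oxazolidin-3-yl]-4-oxobutanoate F1. An Evans syn-aldol reaction of its dibutylboron Z-enolate (Bu2BOTf, iPr2NEt, CH2Cl2, −78 °C) with 6 gives methyl (3S,4S)-3-{[(4S)-4-benzyl-2-oxo-1,3-oxazolidin-3-yl]carbonyl}-4-(3,4-dimethoxyphenyl)-4-hydroxybutanoate F2. This lactonizes (cat. TsOH, toluene) to the trans lactone (4S)-4-benzyl-3-{[(2S,3S)-2-(3,4-dimethoxyphenyl)-5-oxooxolan-3-yl]carbonyl}-1,3-oxazolidin-2-one F3. Cleavage with LiOH/H2O2 (THF–H2O, 0 °C) removes the auxiliary and gives 10.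

Step 6 (oxygenation of a hindered carboxylate/enolate dianion). The dianion may be poorly soluble or sluggish, and the face selectivity has not been shown on the free acid. The fallback changes the order of events so that a neutral lactone is oxidized. It sets out from 11 and comes back at 16. The acid of 11 is reduced first (BH3·SMe2, THF) to (3S,4R,5S)-3-{[4-(benzyloxy)-3,5-dimethoxyphenyl]methyl}-5-(3,4-dimethoxyphenyl)-4-(hydroxymethyl)oxolan-2-one F4. The primary alcohol is benzylated under acid catalysis (benzyl 2,2,2-trichloroacetimidate, cat. TfOH) to (3S,4R,5S)-4-[(benzyloxy)methyl]-3-{[4-(benzyloxy)-3,5-dimethoxyphenyl]methyl}-5-(3,4-dimethoxyphenyl)oxolan-2-one F5. Its mono-anionic potassium enolate is oxidized (KHMDS, then the same oxaziridine or MoOPH), anti to the CH2OBn group, to (3S,4R,5S)-4-[(benzyloxy)methyl]-3-{[4-(benzyloxy)-3,5-dimethoxyphenyl]methyl}-5-(3,4-dimethoxyphenyl)-3-hydroxyoxolan-2-one F6. Hydrogenolysis under the step 8 conditions removes both benzyl ethers, cleaves the benzylic lactone bond and closes the ring to 16.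

Step 8 (hydrogenolysis of the benzylic lactone C–O bond). This cleavage can stall after the fast O-debenzylation, and forcing acid risks ionization next to the stereocentre. The fallback moves the acyl group before the reduction, so that a free benzylic alcohol is cleaved and not a lactone. It sets out from 13 and comes back at 16. Base-mediated acyl migration to the primary alcohol (K2CO3, MeOH, rt) gives (3S,4R)-3-{[4-(benzyloxy)-3,5-dimethoxyphenyl]methyl}-4-[(S)-(3,4-dimethoxyphenyl)(hydroxy)methyl]-3-hydroxyoxolan-2-one F7. Its benzylic alcohol and benzyl ether are then hydrogenolysed (H2, Pd/C, EtOH, cat. HCl) to 16.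

**Further compounds**
F1 | step 4 | methyl 4-[(4S)-4-benzyl-2-oxo-1,3-oxazolidin-3-yl]-4-oxobutanoate | COC(=O)CCC(=O)N1[C@@H](Cc2ccccc2)COC1=O
F2 | step 4 | methyl (3S,4S)-3-{[(4S)-4-benzyl-2-oxo-1,3-oxazolidin-3-yl]carbonyl}-4-(3,4-dimethoxyphenyl)-4-hydroxybutanoate | COC(=O)C[C@@H]([C@H](O)c1ccc(OC)c(OC)c1)C(=O)N1[C@@H](Cc2ccccc2)COC1=O
F3 | step 4 | (4S)-4-benzyl-3-{[(2S,3S)-2-(3,4-dimethoxyphenyl)-5-oxooxolan-3-yl]carbonyl}-1,3-oxazolidin-2-one | O=C([C@H]1CC(=O)O[C@@H]1c1ccc(OC)c(OC)c1)N1[C@@H](Cc2ccccc2)COC1=O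
F4 | step 6 | (3S,4R,5S)-3-{[4-(benzyloxy)-3,5-dimethoxyphenyl]methyl}-5-(3,4-dimethoxyphenyl)-4-(hydroxymethyl)oxolan-2-one | OC[C@H]1[C@H](Cc2cc(OC)c(OCc3ccccc3)c(OC)c2)C(=O)O[C@@H]1c1ccc(OC)c(OC)c1
F5 | step 6 | (3S,4R,5S)-4-[(benzyloxy)methyl]-3-{[4-(benzyloxy)-3,5-dimethoxyphenyl]methyl}-5-(3,4-dimethoxyphenyl)oxolan-2-one | C(OC[C@H]1[C@H](Cc2cc(OC)c(OCc3ccccc3)c(OC)c2)C(=O)O[C@@H]1c1ccc(OC)c(OC)c1)c1ccccc1
F6 | step 6 | (3S,4R,5S)-4-[(benzyloxy)methyl]-3-{[4-(benzyloxy)-3,5-dimethoxyphenyl]methyl}-5-(3,4-dimethoxyphenyl)-3-hydroxyoxolan-2-one | C(OC[C@H]1[C@@](O)(Cc2cc(OC)c(OCc3ccccc3)c(OC)c2)C(=O)O[C@@H]1c1ccc(OC)c(OC)c1)c1ccccc1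
F7 | step 8 | (3S,4R)-3-{[4-(benzyloxy)-3,5-dimethoxyphenyl]methyl}-4-[(S)-(3,4-dimethoxyphenyl)(hydroxy)methyl]-3-hydroxyoxolan-2-one | O[C@H](c1ccc(OC)c(OC)c1)[C@H]1COC(=O)[C@]1(O)Cc1cc(OC)c(OCc2ccccc2)c(OC)c1
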